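**Plan**

- Retrosynthesis: the side chain is cut at its C2=C3 olefin (Wittig) and its C4–C5 bond (acid numbering; cyanomethylation of an allylic bromide made from the E-methyl of a prenyl group). The chroman is cut at the aryl ether bond C8a–O1 and at C4–C4a (B-alkyl Suzuki coupling).
- Enabling feature (chroman = 3,4-dihydro-2H-chromene; O1, C2, C3, C4, C4a, C5–C8, C8a): C2 carries O1, a methyl group, the two-carbon arm C3–C4 and a 4-methylpent-3-enyl arm. This is C3 of (R)-linalool with its hydroxyl, methyl, vinyl and homoprenyl groups, so once C4 is tied to the benzene ring (ring A) only the C8a–O1 bond of the dihydropyran ring (ring B) is missing.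
- Forward: ring A is bought as 2-bromo-1-iodo-3-methylbenzene and oxygenated para to bromine. Hydroboration of linalool and coupling at the iodide join the fragments, palladium closes ring B (the only ring formed), and the chain is grown by five carbons from the prenyl end.
- Stereochemistry: C2 (R) is the carbinol carbon of (R)-linalool and none of its bonds is ever broken. The 6E olefin comes from E-methyl-selective SeO2 oxidation, the 2E olefin from a stabilised ylide.

Key step: step 4

Assumption: (R)-(−)-linalool is used as purchased; since no step touches its carbinol carbon, the enantiomeric purity of 18 should equal that of 5.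

Step 1
Reactants: 1 2-bromo-1-iodo-3-methylbenzene
Product: 3 4-bromo-3-iodo-5-methylphenol, via arylboronic pinacol ester 2 (not isolated)
Conditions: [Ir(OMe)(cod)]2 (1.5 mol%), 4,4'-di-tert-butyl-2,2'-bipyridine (3 mol%), pinacolborane (1.5 equiv), THF, 50 °C; then 30% aq. H2O2, 2 M NaOH, THF, 0 °C → rt; 1 M HCl
Reagents that add atoms: hydrogen peroxide, OO (the phenol oxygen); pinacolborane, CC1(C)OBOC1(C)C (the boryl group of 2 only)
Why: Iridium-catalysed C–H borylation is governed by sterics, so only the C–H with no ortho substituent (C5, para to bromine) should be borylated while C–I and C–Br stay intact, and oxidative C–B cleavage with alkaline peroxide then gives the phenol in the same flask.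

Step 2
Reactants: 3 4-bromo-3-iodo-5-methylphenol
Product: 4 2-bromo-1-iodo-5-(methoxymethoxy)-3-methylbenzene
Conditions: MOMCl, i-Pr2NEt, CH2Cl2, 0 °C → rt
Reagents that add atoms: chloromethyl methyl ether, COCCl
Why: O-alkylation of the phenol with an α-chloro ether (Williamson-type acetal formation) installs a MOM group that should survive aqueous base, palladium catalysis, organolithium and hydride reagents and leave under mild acid.

Step 3
Reactants: 5 (R)-linalool; 4 2-bromo-1-iodo-5-(methoxymethoxy)-3-methylbenzene
Product: 7 (3R)-1-[2-bromo-5-(methoxymethoxy)-3-methylphenyl]-3,7-dimethyloct-6-en-3-ol, via B-alkyl-9-BBN borane 6 (not isolated)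
Conditions: 5 (1.3 equiv), 9-BBN (1.4 equiv, 0.5 M in THF), 0 °C → rt; then 4 (1.0 equiv), Pd(dppf)Cl2 (5 mol%), 3 M aq. K3PO4 (3 equiv), DMF, rt → 45 °C
Reagents that add atoms: 9-borabicyclo[3.3.1]nonane, B1C2CCCC1CCC2 (the boron of 6 only; no heavy atom of it remains in 7)
Why: 9-BBN hydroborates only the monosubstituted vinyl group, anti-Markovnikov (the trisubstituted olefin and the slowly reacting tertiary hydroxyl are left), and the B-alkyl Suzuki–Miyaura coupling should replace only iodine because zerovalent palladium inserts into C–I far faster than into the doubly ortho-flanked C–Br bond; the carbinol carbon is a spectator, so the (R) configuration of linalool is carried into 7.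

Step 4
Reactants: 7 (3R)-1-[2-bromo-5-(methoxymethoxy)-3-methylphenyl]-3,7-dimethyloct-6-en-3-ol
Product: 8 (2R)-6-(methoxymethoxy)-2,8-dimethyl-2-(4-methylpent-3-en-1-yl)chroman
Conditions: Pd(OAc)2 (3 mol%), 2-(di-tert-butylphosphino)-1,1'-binaphthyl (4 mol%), Cs2CO3 (1.5 equiv), toluene, 80 °C
Reagents that add atoms: none
Why: Pd(OAc)2 is reduced in the flask to zerovalent palladium, which as its monophosphine complex inserts into the C8a–Br bond; Cs2CO3 deprotonates the coordinated tertiary hydroxyl, bromide is lost, and C–O reductive elimination from the seven-membered aryl(alkoxo)palladacycle (Pd, C8a, C4a, C4, C3, C2, O1) forms the C8a–O1 bond. The closest known reaction type is the palladium-catalysed intramolecular etherification of aryl bromides with tertiary alcohols under bulky dialkylbiarylphosphine ligands, the C–O variant of Buchwald–Hartwig coupling. Ring B closes as a six-membered ring by bonding O1 to the aryl carbon, not by substitution at C2. No stereocentre is created, and C2 keeps the (R) configuration of linalool because all four of its bonds are spectators. The step needs C–O reductive elimination to outrun hydrodebromination: the alkoxide has no hydrogen on its carbinol carbon, so β-hydride elimination is excluded, the tether keeps oxygen on palladium, and the bulky electron-rich ligand forces elimination at the carbon flanked by the 8-methyl group and the C4 arm. The MOM ether and the trisubstituted olefin, which is too remote for a Heck closure, should be untouched.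

Step 5
Reactants: 8 (2R)-6-(methoxymethoxy)-2,8-dimethyl-2-(4-methylpent-3-en-1-yl)chroman
Product: 9 (2E)-5-[(2R)-6-(methoxymethoxy)-2,8-dimethylchroman-2-yl]-2-methylpent-2-en-1-ol
Conditions: SeO2 (0.3 equiv), t-BuOOH (3 equiv), salicylic acid (0.1 equiv), CH2Cl2, 0 °C → rt
Reagents that add atoms: tert-butyl hydroperoxide, CC(C)(C)OO (terminal oxidant); selenium dioxide, O=[Se]=O (oxygen carrier)
Why: In the Riley allylic oxidation an ene reaction of SeO2 at the more substituted olefin terminus followed by a [2,3]-sigmatropic shift delivers oxygen to the E-methyl group, so the E-allylic alcohol should form with the olefin position and the aryl ether unchanged.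

Step 6
Reactants: 9 (2E)-5-[(2R)-6-(methoxymethoxy)-2,8-dimethylchroman-2-yl]-2-methylpent-2-en-1-ol
Product: 10 (2R)-2-[(3E)-5-bromo-4-methylpent-3-en-1-yl]-6-(methoxymethoxy)-2,8-dimethylchroman
Conditions: CBr4, PPh3, CH2Cl2, 0 °C
Reagents that add atoms: carbon tetrabromide, BrC(Br)(Br)Br
Why: The Appel reaction converts the primary allylic alcohol through its alkoxyphosphonium salt into the bromide by direct SN2 displacement under neutral conditions, which should spare the MOM ether and keep the E geometry.

Step 7
Reactants: 10 (2R)-2-[(3E)-5-bromo-4-methylpent-3-en-1-yl]-6-(methoxymethoxy)-2,8-dimethylchroman; 11 acetonitrile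
Product: 12 (4E)-7-[(2R)-6-(methoxymethoxy)-2,8-dimethylchroman-2-yl]-4-methylhept-4-enenitrile
Conditions: MeCN (5 equiv), n-BuLi (4.5 equiv), THF, −78 °C; then 10, −78 → −40 °C
Reagents that add atoms: acetonitrile 11, CC#N
Why: SN2 alkylation of lithioacetonitrile at the primary allylic bromide adds the two missing chain carbons at the aldehyde oxidation level in masked form, and the excess of the small anion should suppress dialkylation and allylic transposition.

Step 8
Reactants: 12 (4E)-7-[(2R)-6-(methoxymethoxy)-2,8-dimethylchroman-2-yl]-4-methylhept-4-enenitrile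
Product: 14 (4E)-7-[(2R)-6-(methoxymethoxy)-2,8-dimethylchroman-2-yl]-4-methylhept-4-enal, via N-aluminio aldimine 13 (not isolated)
Conditions: i-Bu2AlH (1.3 equiv), toluene, −78 °C; then aq. potassium sodium tartrate, 10% aq. tartaric acid, 0 °C → rt
Reagents that add atoms: water, O (the carbonyl oxygen); diisobutylaluminium hydride, CC(C)C[AlH]CC(C)C (the aluminium group of 13 only)
Why: Partial hydride reduction of a nitrile stops at the N-aluminio aldimine, which cannot be reduced further, and mild aqueous acid hydrolysis should release the aldehyde without touching the MOM ether.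

Step 9
Reactants: 14 (4E)-7-[(2R)-6-(methoxymethoxy)-2,8-dimethylchroman-2-yl]-4-methylhept-4-enal; 15 methyl 2-(triphenylphosphoranylidene)propanoate
Product: 16 methyl (2E,6E)-9-[(2R)-6-(methoxymethoxy)-2,8-dimethylchroman-2-yl]-2,6-dimethylnona-2,6-dienoate
Conditions: 15 (1.3 equiv), CH2Cl2, rt
Reagents that add atoms: ylide 15, COC(=O)C(C)=P(c1ccccc1)(c1ccccc1)c1ccccc1
Why: Wittig olefination with an ester-stabilised α-methyl ylide proceeds through the more stable oxaphosphetane and should give the E-trisubstituted enoate, with the chain trans to the ester.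

Step 10
Reactants: 16 methyl (2E,6E)-9-[(2R)-6-(methoxymethoxy)-2,8-dimethylchroman-2-yl]-2,6-dimethylnona-2,6-dienoate
Product: 17 methyl (2E,6E)-9-[(2R)-6-hydroxy-2,8-dimethylchroman-2-yl]-2,6-dimethylnona-2,6-dienoate
Conditions: HCl (1.25 M in MeOH), MeOH/THF, rt → 40 °C
Reagents that add atoms: none
Why: Acid-catalysed acetal exchange transfers the methoxymethyl group to methanol; the methyl ester is degenerate towards methanolysis, and the dilute acid should leave both trisubstituted olefins and the chroman ether intact.

Step 11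
Reactants: 17 methyl (2E,6E)-9-[(2R)-6-hydroxy-2,8-dimethylchroman-2-yl]-2,6-dimethylnona-2,6-dienoate
Product: 18 (2E,6E)-9-[(2R)-6-hydroxy-2,8-dimethylchroman-2-yl]-2,6-dimethylnona-2,6-dienoic acid
Conditions: LiOH·H2O (5 equiv), THF/MeOH/H2O (degassed, Ar), rt → 45 °C; then 1 M HCl to pH 3
Reagents that add atoms: lithium hydroxide, [Li+].[OH-]
Why: Saponification (acyl–oxygen ester hydrolysis) frees the acid without moving either olefin, since the E-α-methyl enoate is the stable isomer, and exclusion of air protects the intermediate phenoxide from oxidation.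

**Compound list**

1 | 2-bromo-1-iodo-3-methylbenzene | Cc1cccc(I)c1Br | starting material
2 | 2-(4-bromo-3-iodo-5-methylphenyl)-4,4,5,5-tetramethyl-1,3,2-dioxaborolane | Cc1cc(B2OC(C)(C)C(C)(C)O2)cc(I)c1Br | intermediate (not isolated)
3 | 4-bromo-3-iodo-5-methylphenol | Cc1cc(O)cc(I)c1Br | intermediate
4 | 2-bromo-1-iodo-5-(methoxymethoxy)-3-methylbenzene | COCOc1cc(C)c(Br)c(I)c1 | intermediate
5 | (R)-linalool, (3R)-3,7-dimethylocta-1,6-dien-3-ol | CC(C)=CCC[C@@](C)(O)C=C | starting material
6 | (3S)-1-(9-borabicyclo[3.3.1]nonan-9-yl)-3,7-dimethyloct-6-en-3-ol | CC(C)=CCC[C@@](C)(O)CCB1C2CCCC1CCC2 | intermediate (not isolated)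
7 | (3R)-1-[2-bromo-5-(methoxymethoxy)-3-methylphenyl]-3,7-dimethyloct-6-en-3-ol | CC(C)=CCC[C@@](C)(O)CCc1cc(OCOC)cc(C)c1Br | intermediate
8 | (2R)-6-(methoxymethoxy)-2,8-dimethyl-2-(4-methylpent-3-en-1-yl)chroman | CC(C)=CCC[C@]1(C)CCc2cc(OCOC)cc(C)c2O1 | intermediate
9 | (2E)-5-[(2R)-6-(methoxymethoxy)-2,8-dimethylchroman-2-yl]-2-methylpent-2-en-1-ol | OC/C(C)=C/CC[C@]1(C)CCc2cc(OCOC)cc(C)c2O1 | intermediate
10 | (2R)-2-[(3E)-5-bromo-4-methylpent-3-en-1-yl]-6-(methoxymethoxy)-2,8-dimethylchroman | BrC/C(C)=C/CC[C@]1(C)CCc2cc(OCOC)cc(C)c2O1 | intermediate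
11 | acetonitrile | CC#N | starting material
12 | (4E)-7-[(2R)-6-(methoxymethoxy)-2,8-dimethylchroman-2-yl]-4-methylhept-4-enenitrile | N#CCC/C(C)=C/CC[C@]1(C)CCc2cc(OCOC)cc(C)c2O1 | intermediate
13 | N-(diisobutylaluminio) imine of aldehyde 14 | CC(C)C[Al](CC(C)C)N=CCC/C(C)=C/CC[C@]1(C)CCc2cc(OCOC)cc(C)c2O1 | intermediate (not isolated)
14 | (4E)-7-[(2R)-6-(methoxymethoxy)-2,8-dimethylchroman-2-yl]-4-methylhept-4-enal | O=CCC/C(C)=C/CC[C@]1(C)CCc2cc(OCOC)cc(C)c2O1 | intermediate
15 | methyl 2-(triphenylphosphoranylidene)propanoate | COC(=O)C(C)=P(c1ccccc1)(c1ccccc1)c1ccccc1 | starting material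
16 | methyl (2E,6E)-9-[(2R)-6-(methoxymethoxy)-2,8-dimethylchroman-2-yl]-2,6-dimethylnona-2,6-dienoate | COC(=O)/C(C)=C/CC/C(C)=C/CC[C@]1(C)CCc2cc(OCOC)cc(C)c2O1 | intermediate
17 | methyl (2E,6E)-9-[(2R)-6-hydroxy-2,8-dimethylchroman-2-yl]-2,6-dimethylnona-2,6-dienoate | COC(=O)/C(C)=C/CC/C(C)=C/CC[C@]1(C)CCc2cc(O)cc(C)c2O1 | intermediate
18 | (2E,6E)-9-[(2R)-6-hydroxy-2,8-dimethylchroman-2-yl]-2,6-dimethylnona-2,6-dienoic acid | OC(=O)/C(C)=C/CC/C(C)=C/CC[C@]1(C)CCc2cc(O)cc(C)c2O1 | target

**Step count and risks**

Total: 11 steps. Longest linear sequence: 11 steps (1 → 18); (R)-linalool 5 enters at step 3.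

Step 4. Oxidative addition into the electron-rich C–Br bond flanked by two ortho substituents may be slow, and the arylpalladium alkoxide may be diverted to hydrodebromination before C–O reductive elimination. The fallback sets out from 7 and returns at 8, keeping the same C8a–O1 closure but through a copper alkoxide on a more reactive halide. Aromatic Finkelstein exchange (CuI, NaI, trans-N,N'-dimethylcyclohexane-1,2-diamine, dioxane, 110 °C) would give (3R)-1-[2-iodo-5-(methoxymethoxy)-3-methylphenyl]-3,7-dimethyloct-6-en-3-ol F1. An Ullmann-type intramolecular etherification (CuI, 3,4,7,8-tetramethyl-1,10-phenanthroline, Cs2CO3, toluene, 110 °C) would then close ring B to 8, again without touching C2.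

Step 5. The allylic oxidation may stall, run on past the alcohol, or attack the allylic methylene instead of the E-methyl group. The fallback sets out from 8 and returns at 9 by rebuilding the olefin instead of oxidising it.
- Dihydroxylation of the only olefin (OsO4 cat., N-methylmorpholine N-oxide, acetone/H2O) would give 5-[(2S)-6-(methoxymethoxy)-2,8-dimethylchroman-2-yl]-2-methylpentane-2,3-diol F2 as a mixture of carbinol epimers.
- NaIO4 (THF/H2O) would cleave it to 3-[(2S)-6-(methoxymethoxy)-2,8-dimethylchroman-2-yl]propanal F3. The descriptor changes only because the CIP ranking changes; the geometry at C2 is the same.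
- Wittig reaction with ethyl 2-(triphenylphosphoranylidene)propanoate (CH2Cl2, rt) would give ethyl (2E)-5-[(2R)-6-(methoxymethoxy)-2,8-dimethylchroman-2-yl]-2-methylpent-2-enoate F4.
- i-Bu2AlH (CH2Cl2, −78 °C) would reduce the ester to allylic alcohol 9.

Step 3. Transmetalation of the hydroxyl-bearing alkylborane may lag behind protodeboronation, or the discrimination between iodide and bromide may erode. The fallback sets out from 5 and 4 and returns at 7. A Heck reaction under phase-transfer conditions (Pd(OAc)2, Bu4NCl, NaHCO3, DMF, 60 °C) would arylate the vinyl group of linalool at the iodide to give (1E,3R)-1-[2-bromo-5-(methoxymethoxy)-3-methylphenyl]-3,7-dimethylocta-1,6-dien-3-ol F5. The tertiary carbinol cannot be lost by β-hydride elimination. Diimide (2-nitrobenzenesulfonylhydrazide, Et3N, CH2Cl2, rt) would then saturate the disubstituted styrene olefin in preference to the trisubstituted one, without touching C–Br, to give 7.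

**Further compounds**

F1 | step 4 | (3R)-1-[2-iodo-5-(methoxymethoxy)-3-methylphenyl]-3,7-dimethyloct-6-en-3-ol | CC(C)=CCC[C@@](C)(O)CCc1cc(OCOC)cc(C)c1I
F2 | step 5 | 5-[(2S)-6-(methoxymethoxy)-2,8-dimethylchroman-2-yl]-2-methylpentane-2,3-diol | CC(C)(O)C(O)CC[C@]1(C)CCc2cc(OCOC)cc(C)c2O1
F3 | step 5 | 3-[(2S)-6-(methoxymethoxy)-2,8-dimethylchroman-2-yl]propanal | O=CCC[C@]1(C)CCc2cc(OCOC)cc(C)c2O1
F4 | step 5 | ethyl (2E)-5-[(2R)-6-(methoxymethoxy)-2,8-dimethylchroman-2-yl]-2-methylpent-2-enoate | CCOC(=O)/C(C)=C/CC[C@]1(C)CCc2cc(OCOC)cc(C)c2O1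
F5 | step 3 | (1E,3R)-1-[2-bromo-5-(methoxymethoxy)-3-methylphenyl]-3,7-dimethylocta-1,6-dien-3-ol | CC(C)=CCC[C@@](C)(O)/C=C/c1cc(OCOC)cc(C)c1Br
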